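With ring atoms numbered C1 (bearing the side chain) to C6, the C5 carbinol read as a ketone turns the ring into a 5-substituted cyclohex-2-enone (C5=O, C3=C4). That enone is cut into an enal (C1–C3) and an acetoacetate (C4–C6). One amine-catalysed Michael addition followed by acid-driven aldol condensation and decarboxylation forms C6–C1 and C3=C4, closes the ring and sets C1. The precursor is a silyl-capped 2-en-4-ynal whose alkyne is the latent C7=C14 methylene unit. C4 hydroxymethylation, acylation, a ruthenium-catalysed alkene–alkyne coupling and a late carvone-type Luche reduction of the C5 ketone finish the synthesis.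

Key step: step 2

Remark (numbering): C15 is the acyloxymethyl carbon on C4, C7=C14 the exocyclic methylene, C8–C13 the chain with the tertiary carbinol C11; the target is (1S,5S,11R,9E) with the C1 and C5 substituents cis.
Assumption: the sense of induction in step 2 is taken from the accepted shielding model for diarylprolinol silyl ethers (attack on the s-trans (E)-iminium ion anti to the C(Ar)2OSiMe3 group); on this model the (R)-amine delivers 1S.

Step 1
Reactants: 1 3-(trimethylsilyl)prop-2-ynal; 2 (triphenylphosphoranylidene)acetaldehyde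
Product: 3 (2E)-5-(trimethylsilyl)pent-2-en-4-ynal
Conditions: 1 (1.3 equiv), toluene, rt
Reagents that add atoms: none
Why: Wittig olefination with a formyl-stabilised ylide, which should give the (E)-enal, the ynal being far more electrophilic than the enal product so that a second homologation stays minor.

Step 2
Reactants: 3 (2E)-5-(trimethylsilyl)pent-2-en-4-ynal; 4 tert-butyl 3-oxobutanoate
Product: 7 (5S)-5-[(trimethylsilyl)ethynyl]cyclohex-2-en-1-one, via Michael adduct 5 (not isolated), via keto aldehyde 6 (not isolated)
Conditions: (R)-2-{bis[3,5-bis(trifluoromethyl)phenyl][(trimethylsilyl)oxy]methyl}pyrrolidine (10 mol %), PhCO2H (10 mol %), toluene, rt; then TsOH·H2O (20 mol %), toluene, 80 °C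
Reagents that add atoms: none
Why: The amine condenses with 3 to an (E)-iminium ion whose β-carbon (C1) takes up the enol of 4 to form the C6–C1 bond; hot TsOH then removes the tert-butyl ester as isobutene and CO2, and the methyl-ketone enol (C4) adds to the aldehyde carbon (C3) and loses water to give the C3=C4 alkene. This is the amine-catalysed Michael addition of β-ketoesters to enals followed by acid-mediated aldol condensation and decarboxylation, a known route to 5-substituted cyclohex-2-enones, applied here to a 2-en-4-ynal. The six-membered ring closes by a 6-(enolendo)-exo-trig aldol addition. The C1 stereocentre is set by the catalyst: in the s-trans (E)-iminium ion the C(Ar)2OSiMe3 arm of the (R)-amine covers the Si face of C1, so the ketoester should add to the Re face, which corresponds to 1S. The step needs 1,4- rather than 1,6-addition and a single cyclisation mode; the trimethylsilyl cap shields the alkyne terminus, and only the methyl group of the ketone can reach the aldehyde through a six-membered transition state, the other enol leading to a four-membered ring.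

Step 3
Reactants: 7 (5S)-5-[(trimethylsilyl)ethynyl]cyclohex-2-en-1-one
Product: 8 (5S)-2-(hydroxymethyl)-5-[(trimethylsilyl)ethynyl]cyclohex-2-en-1-one
Conditions: 37% aq. HCHO (2 equiv), DMAP (20 mol %), THF/H2O, rt
Reagents that add atoms: formaldehyde, C=O
Why: Morita–Baylis–Hillman reaction, in which DMAP adds reversibly to C3, the enolate is hydroxymethylated at C4 and the amine is expelled, as established for cyclohex-2-enones; C1 is not enolisable and keeps its configuration.

Step 4
Reactants: 8 (5S)-2-(hydroxymethyl)-5-[(trimethylsilyl)ethynyl]cyclohex-2-en-1-one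
Product: 9 [(4S)-6-oxo-4-[(trimethylsilyl)ethynyl]cyclohex-1-en-1-yl]methyl 2-methylpropanoate
Conditions: iPrCOCl (1.2 equiv), pyridine, CH2Cl2, 0 °C
Reagents that add atoms: isobutyryl chloride, CC(C)C(=O)Cl
Why: Acylation of the only hydroxyl group (primary, allylic) with an acid chloride and pyridine, run without a nucleophilic catalyst so that SN2′ exchange at the activated allylic ester is avoided.

Step 5
Reactants: 9 [(4S)-6-oxo-4-[(trimethylsilyl)ethynyl]cyclohex-1-en-1-yl]methyl 2-methylpropanoate
Product: 10 [(4S)-4-ethynyl-6-oxocyclohex-1-en-1-yl]methyl 2-methylpropanoate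
Conditions: AgNO3 (10 mol %), acetone/H2O, rt, dark
Reagents that add atoms: none
Why: Silver-catalysed protodesilylation of an alkynylsilane, in which AgNO3 activates the C(sp)–Si bond towards water and the silver acetylide is protonated in situ; the neutral medium should spare the enone and the isobutyrate, which carbonate in methanol would not.

Step 6
Reactants: 11 (S)-2-methylglycidol
Product: 12 (2R)-2-methylpent-4-ene-1,2-diol
Conditions: vinylmagnesium bromide (3 equiv), CuI (10 mol %), THF, −30 → 0 °C; aq. NH4Cl
Reagents that add atoms: vinylmagnesium bromide, C=C[Mg]Br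
Why: Copper-catalysed Grignard opening of a 2,2-disubstituted epoxide by SN2 attack at its CH2 terminus; the quaternary centre is not touched and its descriptor changes from S to R only through the change in substituent priorities.

Step 7
Reactants: 12 (2R)-2-methylpent-4-ene-1,2-diol
Product: 13 (2R)-2-hydroxy-2-methylpent-4-en-1-yl 2-methylpropanoate
Conditions: iPrCOCl (1.05 equiv), pyridine, CH2Cl2, −20 → 0 °C
Reagents that add atoms: isobutyryl chloride, CC(C)C(=O)Cl
Why: Selective acylation of a primary alcohol beside a tertiary one, which is inert to an acid chloride and pyridine at low temperature.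

Step 8
Reactants: 10 [(4S)-4-ethynyl-6-oxocyclohex-1-en-1-yl]methyl 2-methylpropanoate; 13 (2R)-2-hydroxy-2-methylpent-4-en-1-yl 2-methylpropanoate
Product: 14 (2R,3E)-2-hydroxy-2-methyl-6-[(1S)-4-{[(2-methylpropanoyl)oxy]methyl}-5-oxocyclohex-3-en-1-yl]hepta-3,6-dien-1-yl 2-methylpropanoate
Conditions: 13 (1.5 equiv), [CpRu(MeCN)3]PF6 (10 mol %), acetone, rt
Reagents that add atoms: none
Why: Ruthenium-catalysed alkene–alkyne coupling (formal Alder-ene reaction), in which oxidative cyclisation of the terminal alkyne and the monosubstituted alkene on the CpRu cation joins C7 to C8 (branched mode), and β-hydride elimination from C10 followed by reductive elimination gives the 1,4-diene with an (E)-C9=C10 bond; the trisubstituted enone alkene, the esters and the tertiary alcohol are spectators and no stereocentre is touched.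

Step 9
Reactants: 14 (2R,3E)-2-hydroxy-2-methyl-6-[(1S)-4-{[(2-methylpropanoyl)oxy]methyl}-5-oxocyclohex-3-en-1-yl]hepta-3,6-dien-1-yl 2-methylpropanoate
Product: 15 (2R,3E)-2-hydroxy-6-[(1S,5S)-5-hydroxy-4-{[(2-methylpropanoyl)oxy]methyl}cyclohex-3-en-1-yl]-2-methylhepta-3,6-dien-1-yl 2-methylpropanoate
Conditions: NaBH4 (1.1 equiv), CeCl3·7H2O (1.1 equiv), MeOH, −78 °C
Reagents that add atoms: none
Why: Luche reduction, which reduces the cerium-activated ketone 1,2 and leaves the esters alone; hydride should add axially to the half-chair with the C1 substituent pseudo-equatorial, as in the reduction of carvone to cis-carveol, placing the C5 hydroxyl cis to the side chain (5S).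

Compound list
1 | 3-(trimethylsilyl)prop-2-ynal | C[Si](C)(C)C#CC=O | starting material
2 | (triphenylphosphoranylidene)acetaldehyde | O=CC=P(c1ccccc1)(c1ccccc1)c1ccccc1 | starting material
3 | (2E)-5-(trimethylsilyl)pent-2-en-4-ynal | C[Si](C)(C)C#C/C=C/C=O | intermediate
4 | tert-butyl 3-oxobutanoate | CC(=O)CC(=O)OC(C)(C)C | starting material
5 | tert-butyl (3S)-2-acetyl-3-(2-oxoethyl)-5-(trimethylsilyl)pent-4-ynoate (both C2 epimers) | C[Si](C)(C)C#C[C@H](C(C(C)=O)C(=O)OC(C)(C)C)CC=O | intermediate
6 | (3S)-5-oxo-3-[(trimethylsilyl)ethynyl]hexanal | C[Si](C)(C)C#C[C@H](CC(C)=O)CC=O | intermediate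
7 | (5S)-5-[(trimethylsilyl)ethynyl]cyclohex-2-en-1-one | C[Si](C)(C)C#C[C@H]1CC=CC(=O)C1 | intermediate
8 | (5S)-2-(hydroxymethyl)-5-[(trimethylsilyl)ethynyl]cyclohex-2-en-1-one | C[Si](C)(C)C#C[C@H]1CC=C(CO)C(=O)C1 | intermediate
9 | [(4S)-6-oxo-4-[(trimethylsilyl)ethynyl]cyclohex-1-en-1-yl]methyl 2-methylpropanoate | C[Si](C)(C)C#C[C@H]1CC=C(COC(=O)C(C)C)C(=O)C1 | intermediate
10 | [(4S)-4-ethynyl-6-oxocyclohex-1-en-1-yl]methyl 2-methylpropanoate | C#C[C@H]1CC=C(COC(=O)C(C)C)C(=O)C1 | intermediate
11 | (S)-2-methylglycidol | C1[C@@](C)(O1)CO | starting material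
12 | (2R)-2-methylpent-4-ene-1,2-diol | C=CC[C@@](C)(O)CO | intermediate
13 | (2R)-2-hydroxy-2-methylpent-4-en-1-yl 2-methylpropanoate | C=CC[C@@](C)(O)COC(=O)C(C)C | intermediate
14 | (2R,3E)-2-hydroxy-2-methyl-6-[(1S)-4-{[(2-methylpropanoyl)oxy]methyl}-5-oxocyclohex-3-en-1-yl]hepta-3,6-dien-1-yl 2-methylpropanoate | C=C(C/C=C/[C@@](C)(O)COC(=O)C(C)C)[C@H]1CC=C(COC(=O)C(C)C)C(=O)C1 | intermediate
15 | (2R,3E)-2-hydroxy-6-[(1S,5S)-5-hydroxy-4-{[(2-methylpropanoyl)oxy]methyl}cyclohex-3-en-1-yl]-2-methylhepta-3,6-dien-1-yl 2-methylpropanoate | C=C(C/C=C/[C@@](C)(O)COC(=O)C(C)C)[C@H]1CC=C(COC(=O)C(C)C)[C@@H](O)C1 | target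

Total step count: 9. Longest linear sequence: 7 (steps 1, 2, 3, 4, 5, 8, 9).

Steps most likely to fail

Step 2. The slim alkynyl group may give incomplete enantiofacial discrimination at C1 of the iminium ion, and the hot acid stage may erode what selectivity there is. The fallback replaces asymmetric annulation by resolution and sets out from 3 and 4. Pyrrolidine (20 mol %) and AcOH in toluene at rt, then TsOH·H2O at 80 °C, should lead through the racemic Michael adduct rac-tert-butyl 2-acetyl-3-(2-oxoethyl)-5-(trimethylsilyl)pent-4-ynoate F1 and the racemic keto aldehyde rac-5-oxo-3-[(trimethylsilyl)ethynyl]hexanal F2 (neither isolated) to the racemic enone rac-5-[(trimethylsilyl)ethynyl]cyclohex-2-en-1-one F3. A kinetic resolution by copper-catalysed conjugate addition follows (Cu(OTf)2, a binaphthol-derived phosphoramidite ligand of the antipode that consumes the 5R enone, Et2Zn 0.6 equiv, toluene, −30 °C); this reaction type is known to distinguish the enantiomers of 5-substituted cyclohex-2-enones. It should convert the unwanted enantiomer into the trans adduct (3R,5R)-3-ethyl-5-[(trimethylsilyl)ethynyl]cyclohexan-1-one F4, which is separated, and leave 7, where the route is rejoined.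

Step 8. The cationic ruthenium catalyst may be held back by the 2-(acyloxymethyl)enone, through chelation or ionisation of the activated allylic ester, so that turnover and the branched mode of coupling suffer. The fallback moves the coupling to the alcohol oxidation level and sets out from 9. NaBH4/CeCl3·7H2O in MeOH at −78 °C should give the cis alcohol [(4S,6S)-6-hydroxy-4-[(trimethylsilyl)ethynyl]cyclohex-1-en-1-yl]methyl 2-methylpropanoate F5. TBSOTf and 2,6-lutidine in CH2Cl2 give the silyl ether [(4S,6S)-6-[(tert-butyldimethylsilyl)oxy]-4-[(trimethylsilyl)ethynyl]cyclohex-1-en-1-yl]methyl 2-methylpropanoate F6. AgNO3 (10 mol %) in acetone/H2O frees the alkyne [(4S,6S)-6-[(tert-butyldimethylsilyl)oxy]-4-ethynylcyclohex-1-en-1-yl]methyl 2-methylpropanoate F7. Coupling with 13 under [CpRu(MeCN)3]PF6 in acetone, now on a substrate without a Michael acceptor, should give the diene (2R,3E)-6-[(1S,5S)-5-[(tert-butyldimethylsilyl)oxy]-4-{[(2-methylpropanoyl)oxy]methyl}cyclohex-3-en-1-yl]-2-hydroxy-2-methylhepta-3,6-dien-1-yl 2-methylpropanoate F8. HF·pyridine in THF (non-basic, to avoid acyl migration) removes the silyl ether and the route is rejoined at 15.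

Step 9. Facial selectivity at C5 may be insufficient, or hydride may attack in the SN2′ sense with loss of the allylic isobutyrate. The fallback replaces substrate control by reagent control and sets out from 14. A CBS reduction with (R)-Me-CBS, (3aR)-1-methyl-3,3-diphenyltetrahydro-1H,3H-pyrrolo[1,2-c][1,3,2]oxazaborole (20 mol %), and catecholborane in toluene at −78 °C is used. The C4 alkene side acts as the large group, so this antipode should deliver hydride to the face that gives 5S, matched with the substrate bias, under non-basic conditions. The route is rejoined at 15; no new compound arises (F0).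

Further compounds
F1 | step 2 | rac-tert-butyl 2-acetyl-3-(2-oxoethyl)-5-(trimethylsilyl)pent-4-ynoate | C[Si](C)(C)C#CC(CC=O)C(C(C)=O)C(=O)OC(C)(C)C
F2 | step 2 | rac-5-oxo-3-[(trimethylsilyl)ethynyl]hexanal | C[Si](C)(C)C#CC(CC=O)CC(C)=O
F3 | step 2 | rac-5-[(trimethylsilyl)ethynyl]cyclohex-2-en-1-one | C[Si](C)(C)C#CC1CC=CC(=O)C1
F4 | step 2 | (3R,5R)-3-ethyl-5-[(trimethylsilyl)ethynyl]cyclohexan-1-one | C[Si](C)(C)C#C[C@@H]1C[C@@H](CC)CC(=O)C1
F5 | step 8 | [(4S,6S)-6-hydroxy-4-[(trimethylsilyl)ethynyl]cyclohex-1-en-1-yl]methyl 2-methylpropanoate | C[Si](C)(C)C#C[C@H]1CC=C(COC(=O)C(C)C)[C@@H](O)C1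
F6 | step 8 | [(4S,6S)-6-[(tert-butyldimethylsilyl)oxy]-4-[(trimethylsilyl)ethynyl]cyclohex-1-en-1-yl]methyl 2-methylpropanoate | C[Si](C)(C)C#C[C@H]1CC=C(COC(=O)C(C)C)[C@@H](O[Si](C)(C)C(C)(C)C)C1
F7 | step 8 | [(4S,6S)-6-[(tert-butyldimethylsilyl)oxy]-4-ethynylcyclohex-1-en-1-yl]methyl 2-methylpropanoate | C#C[C@H]1CC=C(COC(=O)C(C)C)[C@@H](O[Si](C)(C)C(C)(C)C)C1
F8 | step 8 | (2R,3E)-6-[(1S,5S)-5-[(tert-butyldimethylsilyl)oxy]-4-{[(2-methylpropanoyl)oxy]methyl}cyclohex-3-en-1-yl]-2-hydroxy-2-methylhepta-3,6-dien-1-yl 2-methylpropanoate | C=C(C/C=C/[C@@](C)(O)COC(=O)C(C)C)[C@H]1CC=C(COC(=O)C(C)C)[C@@H](O[Si](C)(C)C(C)(C)C)C1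
F0 | step 9 | none | none
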